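**Retrosynthetic overview**
- The pyranone ring is the only ring made, and it is closed last: flavone ⇐ 2'-hydroxychalcone by oxidative cyclisation (I2/DMSO).
- Key C–C bond (chalcone Cα–Cβ): intermolecular Claisen–Schmidt aldol condensation of 2'-hydroxy-3',5',6'-trimethoxyacetophenone with 2,5-dimethoxybenzaldehyde.
- The hydroxyacetophenone ⇐ symmetric 2,3,5,6-tetramethoxyacetophenone by chelation-controlled mono-demethylation (both ortho-OMe groups are equivalent).
- The tetramethoxyacetophenone ⇐ 1,2,4,5-tetramethoxybenzene by ortho-lithiation/acylation (both ring C–H are equivalent).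
- 1,2,4,5-Tetramethoxybenzene ⇐ 2,4,5-trimethoxyphenol ⇐ 2,4,5-trimethoxybenzaldehyde (Baeyer–Villiger); both benzene rings are bought.

Assumption: the target has no stereocentre, so "single enantiomer" means the one achiral compound drawn. Small reagents are not numbered; they are given by name and SMILES in each step.

**Step 1**
Reactants: 1 2,4,5-trimethoxybenzaldehyde
Product: 3 2,4,5-trimethoxyphenol, via aryl formate 2 (not isolated)
Conditions: mCPBA (1.2 equiv), CH2Cl2, 0 °C → rt; NaHCO3 wash; then MeOH, cat. HCl, rt, N2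
Reagents that add atoms: meta-chloroperoxybenzoic acid (mCPBA), O=C(OO)c1cccc(Cl)c1
Why: Baeyer–Villiger (Dakin-type) oxidation, in which the electron-rich aryl group migrates to oxygen in preference to hydrogen, followed by acid-catalysed transesterification of the labile formate; no stereocentre is involved.

**Step 2**
Reactants: 3 2,4,5-trimethoxyphenol
Product: 4 1,2,4,5-tetramethoxybenzene
Conditions: MeI (1.5 equiv), K2CO3 (2 equiv), acetone, reflux, N2
Reagents that add atoms: iodomethane, CI
Why: Williamson O-methylation (SN2) of the phenoxide gives the symmetric arene whose two remaining C–H positions are equivalent, which removes any regiochemical question from the next step.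

**Step 3**
Reactants: 4 1,2,4,5-tetramethoxybenzene
Product: 7 1-(2,3,5,6-tetramethoxyphenyl)ethan-1-one, via aryllithium 5 (not isolated), via lithium hemiaminal alkoxide 6 (not isolated)
Conditions: n-BuLi (1.2 equiv), TMEDA (1.2 equiv), THF, 0 °C, 1 h; then MeC(O)N(OMe)Me (1.5 equiv), −78 °C → rt; 1 M HCl quench
Reagents that add atoms: N-methoxy-N-methylacetamide, CON(C)C(C)=O
Why: Directed ortho-metalation at the C–H flanked by two methoxy groups, then Weinreb ketone synthesis, where the chelated tetrahedral adduct survives until the quench and so prevents over-addition.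

**Step 4**
Reactants: 7 1-(2,3,5,6-tetramethoxyphenyl)ethan-1-one
Product: 9 1-(2-hydroxy-3,5,6-trimethoxyphenyl)ethan-1-one, via dichloroboron chelate 8 (not isolated)
Conditions: BCl3 (1.1 equiv, 1 M in CH2Cl2), CH2Cl2, −78 → 0 °C; then H2O
Reagents that add atoms: none
Why: Chelation-controlled Lewis-acid ether cleavage, in which carbonyl-bound BCl3 removes one of the two symmetry-equivalent ortho-methyl groups and the resulting six-membered boron chelate protects the other methoxy groups.

**Step 5**
Reactants: 9 1-(2-hydroxy-3,5,6-trimethoxyphenyl)ethan-1-one, 10 2,5-dimethoxybenzaldehyde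
Product: 12 (E)-1-(2-hydroxy-3,5,6-trimethoxyphenyl)-3-(2,5-dimethoxyphenyl)prop-2-en-1-one, via aldol adduct 11 (not isolated)
Conditions: KOH (50% aq., 10 equiv), EtOH, rt, 48 h; then 1 M HCl to pH 3–4
Reagents that add atoms: none
Why: Claisen–Schmidt crossed aldol condensation of the methyl-ketone enolate with a non-enolisable aldehyde, where E1cB dehydration removes the carbinol stereocentre of the adduct and gives the thermodynamically favoured E-enone.

**Step 6**
Reactants: 12 (E)-1-(2-hydroxy-3,5,6-trimethoxyphenyl)-3-(2,5-dimethoxyphenyl)prop-2-en-1-one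
Product: 15 2-(2,5-dimethoxyphenyl)-5,6,8-trimethoxy-4H-chromen-4-one, via racemic flavanone 13 (not isolated), via 3-iodoflavanone 14 (not isolated)
Conditions: I2 (10 mol%), DMSO, 130 °C, 3 h; aq. Na2S2O3 wash
Reagents that add atoms: none
Why: Iodine-catalysed oxidative cyclisation (6-endo oxa-Michael closure, α-iodination, loss of HI, DMSO re-oxidising HI to I2), which destroys the transient stereocentres and leaves the achiral flavone.

**Compound list**
1 | 2,4,5-trimethoxybenzaldehyde | COc1cc(OC)c(OC)cc1C=O | starting material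
2 | 2,4,5-trimethoxyphenyl formate | COc1cc(OC)c(OC)cc1OC=O | intermediate
3 | 2,4,5-trimethoxyphenol | COc1cc(OC)c(OC)cc1O | intermediate
4 | 1,2,4,5-tetramethoxybenzene | COc1cc(OC)c(OC)cc1OC | intermediate
5 | (2,3,5,6-tetramethoxyphenyl)lithium | [Li]c1c(OC)c(OC)cc(OC)c1OC | intermediate
6 | lithium 1-[methoxy(methyl)amino]-1-(2,3,5,6-tetramethoxyphenyl)ethan-1-olate | [Li+].CON(C)C(C)([O-])c1c(OC)c(OC)cc(OC)c1OC | intermediate
7 | 1-(2,3,5,6-tetramethoxyphenyl)ethan-1-one | CC(=O)c1c(OC)c(OC)cc(OC)c1OC | intermediate
8 | dichloroboron chelate of 9 (2,2-dichloro-5,6,8-trimethoxy-4-methyl-1,3,2-benzodioxaborinine, zwitterionic form) | CC1=[O+][B-](Cl)(Cl)Oc2c(OC)cc(OC)c(OC)c12 | intermediate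
9 | 1-(2-hydroxy-3,5,6-trimethoxyphenyl)ethan-1-one | CC(=O)c1c(O)c(OC)cc(OC)c1OC | intermediate
10 | 2,5-dimethoxybenzaldehyde | COc1ccc(OC)c(C=O)c1 | starting material
11 | racemic 3-hydroxy-1-(2-hydroxy-3,5,6-trimethoxyphenyl)-3-(2,5-dimethoxyphenyl)propan-1-one | COc1ccc(OC)c(C(O)CC(=O)c2c(O)c(OC)cc(OC)c2OC)c1 | intermediate
12 | (E)-1-(2-hydroxy-3,5,6-trimethoxyphenyl)-3-(2,5-dimethoxyphenyl)prop-2-en-1-one | COc1ccc(OC)c(/C=C/C(=O)c2c(O)c(OC)cc(OC)c2OC)c1 | intermediate
13 | racemic 2-(2,5-dimethoxyphenyl)-5,6,8-trimethoxychroman-4-one | COc1ccc(OC)c(C2CC(=O)c3c(OC)c(OC)cc(OC)c3O2)c1 | intermediate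
14 | racemic 3-iodo-2-(2,5-dimethoxyphenyl)-5,6,8-trimethoxychroman-4-one (diastereomer mixture) | COc1ccc(OC)c(C2Oc3c(OC)cc(OC)c(OC)c3C(=O)C2I)c1 | intermediate
15 | 2-(2,5-dimethoxyphenyl)-5,6,8-trimethoxy-4H-chromen-4-one (5,6,8,2',5'-pentamethoxyflavone) | COc1ccc(OC)c(-c2cc(=O)c3c(OC)c(OC)cc(OC)c3o2)c1 | target

**Totals**
Total step count: 6. Longest linear sequence: 6 steps (1 → 15); aldehyde 10 is bought and enters at step 5.

**Three steps most likely to fail, with fallbacks**

Step 3 (ortho-lithiation/Weinreb acylation). The hindered aryllithium may deprotonate the Weinreb acetamide instead of adding, returning 4. The fallback sets out from phenol 3 and comes back at hydroxyacetophenone 9, replacing steps 2–4 by an electrophilic ortho-acylation. Phenol 3 is acetylated (Ac2O, pyridine, cat. DMAP, rt) to 2,4,5-trimethoxyphenyl acetate F1. Fries rearrangement (BF3·OEt2, 3 equiv, AcOH, 90 °C) moves the acetyl group to the only free position ortho to the phenolic oxygen, the para position being blocked by OMe. This gives the difluoroboron chelate of the ortho-hydroxy ketone F2, which brief reflux in aqueous EtOH cleaves to 9. The caveat is that the other free ring position, between two OMe groups, is also activated, so regioselectivity rests on the chelate being the thermodynamic sink.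

Step 5 (aldol condensation of a 2,6-disubstituted acetophenone). The twisted, hindered ketone may condense slowly, and aldehyde 10 may undergo Cannizzaro loss. Partial closure of 12 to flavanone 13 is harmless because both converge in step 6. The fallback sets out from 9 and comes back at target 15, replacing steps 5 and 6 by an intermolecular Claisen-type acylation and cyclodehydration. Ketone 9 is treated with LiHMDS (3.5 equiv, THF, −78 °C) to give the dilithium enolate-phenolate F3. This is C-acylated with 2,5-dimethoxybenzoyl chloride (COc1ccc(OC)c(C(Cl)=O)c1, 1.0 equiv, −78 °C → rt, HCl quench) to give 1-(2-hydroxy-3,5,6-trimethoxyphenyl)-3-(2,5-dimethoxyphenyl)propane-1,3-dione F4. Catalytic H2SO4 in AcOH at 95 °C closes this to the cyclic hemiketal 2-hydroxy-2-(2,5-dimethoxyphenyl)-5,6,8-trimethoxychroman-4-one F5, which dehydrates in the same pot to 15.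

Step 6 (I2/DMSO oxidative cyclisation). Risks are iodination of the electron-rich rings, partial loss of the 5-OMe group, or stalling at the flavanone. The fallback sets out from chalcone 12 and comes back at 15 by separating ring closure from dehydrogenation and using a quinone hydride acceptor instead of halogenation/elimination. Chalcone 12 is isomerised with NaOAc (3 equiv) in refluxing EtOH and the racemic flavanone 13, already in the compound list, is isolated. It is then dehydrogenated with DDQ (2 equiv) in refluxing 1,4-dioxane to 15. This fallback makes no new compound (F0).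

**Further compounds**
F1 | step 3 | 2,4,5-trimethoxyphenyl acetate | COc1cc(OC)c(OC)cc1OC(C)=O
F2 | step 3 | difluoroboron chelate of 1-(2-hydroxy-3,5,6-trimethoxyphenyl)ethan-1-one | CC1=[O+][B-](F)(F)Oc2c(OC)cc(OC)c(OC)c12
F3 | step 5 | dilithium enolate-phenolate of 1-(2-hydroxy-3,5,6-trimethoxyphenyl)ethan-1-one | [Li+].[Li+].C=C([O-])c1c([O-])c(OC)cc(OC)c1OC
F4 | step 5 | 1-(2-hydroxy-3,5,6-trimethoxyphenyl)-3-(2,5-dimethoxyphenyl)propane-1,3-dione | COc1ccc(OC)c(C(=O)CC(=O)c2c(O)c(OC)cc(OC)c2OC)c1
F5 | step 5 | racemic 2-hydroxy-2-(2,5-dimethoxyphenyl)-5,6,8-trimethoxychroman-4-one | COc1ccc(OC)c(C2(O)CC(=O)c3c(OC)c(OC)cc(OC)c3O2)c1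
F0 | step 6 | none | none
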